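**Plan**

- Retrosynthesis: cut first the enol-ester C–O bond to the senecioyl group, then return the two side-chain carbonyls to a diol acetonide. Next cut the pyranone C4–C4a bond (aryl propiolate), then the ester O1–C2 bond, and last the side-chain C1'=C2' bond (Wittig) to reach 2-hydroxy-6-methoxybenzaldehyde.
- Enabling feature: coumarin C4a lies para to the C7 methoxy group and is the only unsubstituted position ortho to O1, and C3 and C4 carry no substituent. A propiolate on O1 can therefore close the pyranone ring by arene attack.
- Forward: the five-carbon side chain is joined by Wittig olefination, dihydroxylated and masked as an acetonide. The phenol is then acylated with propiolic acid and the pyranone ring, the only ring built, is closed by cationic monovalent gold. The diol is finally unmasked, oxidised to the 1,2-dione and O-acylated.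
- Stereochemistry: the target has no stereocentre. The two transient carbinol centres arise from syn-dihydroxylation of the Z-alkene (racemic) and vanish on oxidation. The enol-ester terminus carries two methyl groups, so no alkene geometry has to be set.

Key step: step 7

Remark: intermediates 6–8 and 10–12 are racemic and are named and drawn by relative configuration (one enantiomer shown). Any E-alkene formed in step 2 would give the trans-acetonide series, which converges on the same dione 13.

**Route**

Step 1
Reactants: 1 2-hydroxy-6-methoxybenzaldehyde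
Product: 2 2-[(tert-butyldimethylsilyl)oxy]-6-methoxybenzaldehyde
Conditions: TBSCl, imidazole, DMF, 0 °C → rt
Reagents that add atoms: tert-butyldimethylsilyl chloride, CC(C)(C)[Si](C)(C)Cl
Why: Imidazole-promoted silyl ether formation masks the phenol, so one equivalent of ylide suffices in step 2 and the later acetonide can form only on the 1,2-diol and not as a benzodioxine bridging the phenol and the benzylic oxygen.

Step 2
Reactants: 2 2-[(tert-butyldimethylsilyl)oxy]-6-methoxybenzaldehyde; 3 isobutyltriphenylphosphonium bromide
Product: 5 tert-butyl{3-methoxy-2-[(1Z)-3-methylbut-1-en-1-yl]phenoxy}dimethylsilane, via triphenyl(2-methylpropylidene)phosphorane 4 (not isolated)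
Conditions: 3, KN(SiMe3)2, THF, 0 °C; then 2, −78 °C → rt
Reagents that add atoms: isobutyltriphenylphosphonium bromide (compound 3), CC(C)C[P+](c1ccccc1)(c1ccccc1)c1ccccc1.[Br-]
Why: Wittig olefination with a non-stabilised ylide under lithium-free conditions passes through a kinetically formed cis-oxaphosphetane and should give mainly the Z-alkene.

Step 3
Reactants: 5 tert-butyl{3-methoxy-2-[(1Z)-3-methylbut-1-en-1-yl]phenoxy}dimethylsilane
Product: 6 (1R*,2S*)-1-{2-[(tert-butyldimethylsilyl)oxy]-6-methoxyphenyl}-3-methylbutane-1,2-diol
Conditions: OsO4 (cat.), N-methylmorpholine N-oxide, acetone/H2O, rt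
Reagents that add atoms: osmium tetroxide, O=[Os](=O)(=O)=O; N-methylmorpholine N-oxide, C[N+]1([O-])CCOCC1; water, O
Why: Upjohn dihydroxylation adds both oxygens to one face of the Z-alkene in a concerted cycloaddition, so the (1R*,2S*) diol is set by the alkene geometry, in racemic form.

Step 4
Reactants: 6 (1R*,2S*)-1-{2-[(tert-butyldimethylsilyl)oxy]-6-methoxyphenyl}-3-methylbutane-1,2-diol
Product: 7 tert-butyl{2-[(4R*,5S*)-2,2-dimethyl-5-(propan-2-yl)-1,3-dioxolan-4-yl]-3-methoxyphenoxy}dimethylsilane
Conditions: 2,2-dimethoxypropane, PPTS (cat.), CH2Cl2, rt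
Reagents that add atoms: 2,2-dimethoxypropane, COC(C)(C)OC
Why: Acid-catalysed transketalisation (acetonide formation) closes the dioxolane on the only diol present and carries the (1R*,2S*) relationship over as the cis-4,5 arrangement, while the aryl silyl ether tolerates the mild acid.

Step 5
Reactants: 7 tert-butyl{2-[(4R*,5S*)-2,2-dimethyl-5-(propan-2-yl)-1,3-dioxolan-4-yl]-3-methoxyphenoxy}dimethylsilane
Product: 8 2-[(4R*,5S*)-2,2-dimethyl-5-(propan-2-yl)-1,3-dioxolan-4-yl]-3-methoxyphenol
Conditions: TBAF, THF, 0 °C; aq. NH4Cl work-up
Reagents that add atoms: none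
Why: Fluoride-induced desilylation, driven by the strong Si–F bond, frees the phenol, and the acetonide is inert to fluoride.

Step 6
Reactants: 8 2-[(4R*,5S*)-2,2-dimethyl-5-(propan-2-yl)-1,3-dioxolan-4-yl]-3-methoxyphenol; 9 propiolic acid
Product: 10 2-[(4R*,5S*)-2,2-dimethyl-5-(propan-2-yl)-1,3-dioxolan-4-yl]-3-methoxyphenyl prop-2-ynoate
Conditions: DCC, DMAP (cat.), CH2Cl2, 0 °C → rt
Reagents that add atoms: propiolic acid (compound 9), C#CC(=O)O
Why: Steglich esterification activates the acid as its O-acylisourea and transfers the acyl group to the phenol at low temperature, where the acetonide and the terminal alkyne should persist.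

Step 7
Reactants: 10 2-[(4R*,5S*)-2,2-dimethyl-5-(propan-2-yl)-1,3-dioxolan-4-yl]-3-methoxyphenyl prop-2-ynoate
Product: 11 8-[(4R*,5S*)-2,2-dimethyl-5-(propan-2-yl)-1,3-dioxolan-4-yl]-7-methoxy-2H-chromen-2-one
Conditions: [JohnPhosAu(MeCN)]SbF6 (3 mol %; JohnPhos = (2-biphenylyl)di-tert-butylphosphine), dry CH2Cl2, rt
Reagents that add atoms: none
Why: The cationic monovalent gold complex binds the propiolate triple bond and makes its terminal carbon electrophilic; the arene carbon para to the methoxy group and ortho to the ester oxygen attacks it in a Friedel–Crafts sense, and rearomatisation followed by protodeauration of the vinylgold species gives the coumarin with C3 and C4 unsubstituted. The closest known reaction type is the gold-catalysed intramolecular hydroarylation of aryl propiolates to coumarins. The pyranone ring closes in the 6-endo-dig mode through the new C4–C4a bond. No stereocentre is created and the two acetonide centres are spectators. The step needs attack at the free position ortho to the ester oxygen and not ipso attack or reaction elsewhere; this is secured because the other ortho position carries the dioxolanyl group, the free one is the most electron-rich carbon of the ring, and ipso closure would have to occur at an oxygen-bearing carbon meta to the methoxy group. The side chain is held as an acetonide and not as a ketone so that the arene stays nucleophilic.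

Step 8
Reactants: 11 8-[(4R*,5S*)-2,2-dimethyl-5-(propan-2-yl)-1,3-dioxolan-4-yl]-7-methoxy-2H-chromen-2-one
Product: 12 8-[(1R*,2S*)-1,2-dihydroxy-3-methylbutyl]-7-methoxy-2H-chromen-2-one
Conditions: AcOH/H2O (4:1), 40 °C
Reagents that add atoms: none
Why: Acid-catalysed acetonide hydrolysis releases the diol with its own oxygens, and the lactone and the aryl methyl ether tolerate this mild acid.

Step 9
Reactants: 12 8-[(1R*,2S*)-1,2-dihydroxy-3-methylbutyl]-7-methoxy-2H-chromen-2-one
Product: 13 1-(7-methoxy-2-oxo-2H-chromen-8-yl)-3-methylbutane-1,2-dione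
Conditions: (COCl)2, DMSO, CH2Cl2, −78 °C; then Et3N, −78 → 0 °C
Reagents that add atoms: none
Why: In a double Swern oxidation both secondary hydroxyls are activated as alkoxysulfonium ions and eliminated by the amine at low temperature, which should give the 1,2-dione without C–C cleavage and removes both stereocentres.

Step 10
Reactants: 13 1-(7-methoxy-2-oxo-2H-chromen-8-yl)-3-methylbutane-1,2-dione; 14 3-methylbut-2-enoyl chloride
Product: 16 kimcuongin [1-(7-methoxy-2-oxo-2H-chromen-8-yl)-3-methyl-1-oxobut-2-en-2-yl 3-methylbut-2-enoate], via potassium enolate 15 (not isolated)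
Conditions: KN(SiMe3)2, THF, −78 °C; then 14, −78 → 0 °C
Reagents that add atoms: 3-methylbut-2-enoyl chloride (compound 14), CC(C)=CC(=O)Cl
Why: Enolate O-acylation: the isopropyl methine is the only acidic C–H of 13, and its potassium enolate should be acylated at oxygen by the hard acid chloride because the carbon terminus is fully substituted.

**Compound list**

1 | 2-hydroxy-6-methoxybenzaldehyde | COc1cccc(O)c1C=O | starting material
2 | 2-[(tert-butyldimethylsilyl)oxy]-6-methoxybenzaldehyde | COc1cccc(O[Si](C)(C)C(C)(C)C)c1C=O | intermediate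
3 | isobutyltriphenylphosphonium bromide | CC(C)C[P+](c1ccccc1)(c1ccccc1)c1ccccc1.[Br-] | starting material
4 | triphenyl(2-methylpropylidene)phosphorane | CC(C)C=P(c1ccccc1)(c1ccccc1)c1ccccc1 | intermediate (not isolated)
5 | tert-butyl{3-methoxy-2-[(1Z)-3-methylbut-1-en-1-yl]phenoxy}dimethylsilane | COc1cccc(O[Si](C)(C)C(C)(C)C)c1/C=C\C(C)C | intermediate
6 | (1R*,2S*)-1-{2-[(tert-butyldimethylsilyl)oxy]-6-methoxyphenyl}-3-methylbutane-1,2-diol (racemic) | COc1cccc(O[Si](C)(C)C(C)(C)C)c1[C@@H](O)[C@@H](O)C(C)C | intermediate
7 | tert-butyl{2-[(4R*,5S*)-2,2-dimethyl-5-(propan-2-yl)-1,3-dioxolan-4-yl]-3-methoxyphenoxy}dimethylsilane (racemic cis acetonide) | COc1cccc(O[Si](C)(C)C(C)(C)C)c1[C@H]1OC(C)(C)O[C@H]1C(C)C | intermediate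
8 | 2-[(4R*,5S*)-2,2-dimethyl-5-(propan-2-yl)-1,3-dioxolan-4-yl]-3-methoxyphenol (racemic) | COc1cccc(O)c1[C@H]1OC(C)(C)O[C@H]1C(C)C | intermediate
9 | propiolic acid | C#CC(=O)O | starting material
10 | 2-[(4R*,5S*)-2,2-dimethyl-5-(propan-2-yl)-1,3-dioxolan-4-yl]-3-methoxyphenyl prop-2-ynoate (racemic) | C#CC(=O)Oc1cccc(OC)c1[C@H]1OC(C)(C)O[C@H]1C(C)C | intermediate
11 | 8-[(4R*,5S*)-2,2-dimethyl-5-(propan-2-yl)-1,3-dioxolan-4-yl]-7-methoxy-2H-chromen-2-one (racemic) | COc1ccc2ccc(=O)oc2c1[C@H]1OC(C)(C)O[C@H]1C(C)C | intermediate
12 | 8-[(1R*,2S*)-1,2-dihydroxy-3-methylbutyl]-7-methoxy-2H-chromen-2-one (racemic) | COc1ccc2ccc(=O)oc2c1[C@@H](O)[C@@H](O)C(C)C | intermediate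
13 | 1-(7-methoxy-2-oxo-2H-chromen-8-yl)-3-methylbutane-1,2-dione | COc1ccc2ccc(=O)oc2c1C(=O)C(=O)C(C)C | intermediate
14 | 3-methylbut-2-enoyl chloride | CC(C)=CC(=O)Cl | starting material
15 | potassium 1-(7-methoxy-2-oxo-2H-chromen-8-yl)-3-methyl-1-oxobut-2-en-2-olate | COc1ccc2ccc(=O)oc2c1C(=O)C([O-])=C(C)C.[K+] | intermediate (not isolated)
16 | kimcuongin; 1-(7-methoxy-2-oxo-2H-chromen-8-yl)-3-methyl-1-oxobut-2-en-2-yl 3-methylbut-2-enoate | COc1ccc2ccc(=O)oc2c1C(=O)C(OC(=O)C=C(C)C)=C(C)C | target

**Step count**

Total step count: 10. Longest linear sequence: 10 steps (1 → 16).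

**Steps most likely to fail**

Step 7. The ring closure may stall because the terminal alkyne is drawn into a gold acetylide or digold resting state. The Lewis-acidic metal may also open the benzylic acetonide, after which traces of water hydrate the alkyne. The fallback closes the pyranone at the lactone end and sets out from phenol 8, bypassing steps 6 and 7. Ortho-formylation with MgCl2, Et3N and paraformaldehyde in MeCN at reflux can only occur at the single free ortho position. It should give 3-[(4R*,5S*)-2,2-dimethyl-5-(propan-2-yl)-1,3-dioxolan-4-yl]-2-hydroxy-4-methoxybenzaldehyde F1. Heating F1 with Ph3P=CHCO2Et in N,N-diethylaniline at reflux should form ethyl (2E)-3-{3-[(4R*,5S*)-2,2-dimethyl-5-(propan-2-yl)-1,3-dioxolan-4-yl]-2-hydroxy-4-methoxyphenyl}prop-2-enoate F2. F2 should isomerise and lactonise in the same pot with loss of ethanol, returning to the route at 11.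

Step 9. The glycol C–C bond may be cleaved, or the chlorosulfonium reagent may attack the enol of the newly formed dione (α-chlorination or methylthiomethylation). Over-oxidation or incomplete oxidation would follow. The fallback sets out from diol 12 and oxidises in two separate base-free stages with iodine-based reagents. 2-Iodoxybenzoic acid (1.2 equiv) in EtOAc at 75 °C should oxidise the benzylic hydroxyl first to give (±)-8-(2-hydroxy-3-methylbutanoyl)-7-methoxy-2H-chromen-2-one F3. F3 is isolated and taken with Dess–Martin periodinane in CH2Cl2 at rt to the dione, returning to the route at 13. No glycol is present in the second stage, so cleavage is excluded there.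

Step 10. The acid chloride may be deprotonated at its γ-methyl group to a vinylketene, which would deliver the deconjugated 3-methylbut-3-enoate. Acylation may also be diverted to carbon. The fallback sets out from dione 13 and gives up both the preformed metal enolate and the acid chloride. Soft enolisation with Et3N and acyl transfer from 3-methylbut-2-enoic anhydride through the N-acylpyridinium of catalytic DMAP (CH2Cl2, rt) should acylate the enol oxygen directly. It returns to the route at 16, and no new compound is made on this path (F0).

**Further compounds**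

F1 | step 7 | 3-[(4R*,5S*)-2,2-dimethyl-5-(propan-2-yl)-1,3-dioxolan-4-yl]-2-hydroxy-4-methoxybenzaldehyde (racemic) | COc1ccc(C=O)c(O)c1[C@H]1OC(C)(C)O[C@H]1C(C)C
F2 | step 7 | ethyl (2E)-3-{3-[(4R*,5S*)-2,2-dimethyl-5-(propan-2-yl)-1,3-dioxolan-4-yl]-2-hydroxy-4-methoxyphenyl}prop-2-enoate (racemic) | CCOC(=O)/C=C/c1ccc(OC)c([C@H]2OC(C)(C)O[C@H]2C(C)C)c1O
F3 | step 9 | (±)-8-(2-hydroxy-3-methylbutanoyl)-7-methoxy-2H-chromen-2-one (2S enantiomer drawn) | COc1ccc2ccc(=O)oc2c1C(=O)[C@@H](O)C(C)C
F0 | step 10 | none | none
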